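The ratio of product to intermediate in the dawn run, 0.500 after 40.0 h, can be read two ways, and the row asked for hangs on which one is right.

| flask | substrate | coupling partner | remark | time |
|---|---|---|---|---|
| dawn | 0.013 M | 0.0025 M (in portions, 4) | run made earlier; portions every 8.0 h |  |
| east | 0.020 M | 0.00250 M (in portions, 4) | the portions of coupling partner follow each other after 8.0 h, the first at the start | 3.0 d |
| north-east | 0.020 M | 0.00800 M (in portions, 4) | the portions of coupling partner follow each other after 8.0 h, the first at the start | 3.0 d |
| north | 0.020 M | 0.0200 M (in portions, 4) | the portions of coupling partner follow each other after 8.0 h, the first at the start | 3.0 d |
| west | 0.020 M | 0.0600 M (in portions, 4) | the portions of coupling partner follow each other after 8.0 h, the first at the start | 3.0 d |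
| south-east | 0.020 M | 0.200 M (in portions, 4) | the portions of coupling partner follow each other after 8.0 h, the first at the start | 3.0 d |

- dawn (time / h: intermediate / %, product / %): 3.00: 0.2, 0.6; 6.00: 0.6, 0; 10.0: 1.0, 0.3; 15.0: 1.1, 0.7; 25.0: 2.5, 1.2; 40.0: 4.6, 2.3

(standard deviation of a reading: 0.3 percentage points)

- "hardly changes" means that all values lie within two and a half points (for a concentration: within two and a half percent of the largest)

* amount of intermediate at the end, in percent of the substrate charged for east, north-east, north, west, south-east, in this order
* how the row runs (rises, then falls / falls, then rises / rises all the way / hardly changes / falls all the way)

Two chemists argue over that ratio. The first holds that the intermediate takes a second share of coupling partner to become product. Both steps then speed up together with partner, their speeds keep a ratio of about 12, and the intermediate stays near one part in 11 of the substrate.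

The second holds that the intermediate turns into product by itself, on a clock that partner does not touch. I reckon with this view, though the dawn readings cannot separate the two. The intermediate climbed roughly in a straight line, so its average was about 2.30%. Dividing the product by that average and by the time gives a decay constant of 0.0250 h⁻¹, a half-life of 27.7 h.

The substrate used by then, 6.90%, divided by the partner's concentration summed over time, 252 M·s, gives the first step's constant, 2.74 × 10⁻⁴ M⁻¹ s⁻¹. That sum counts the partner as unspent, so the constant is on the low side.

The quantity to carry is the crossing level, the partner concentration at which substrate goes to intermediate on the same clock as intermediate goes to product: the decay constant over the first step's constant, 0.0254 M. Below it the first step is the rate-limiting step. Above it the substrate goes first and the intermediate is left to decay.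

Partner is spent one for one with substrate, so the charge that still leaves the crossing level once the substrate is used is 0.0454 M. I therefore expect the row to rise to a top between north and west. With equal clocks, the intermediate at the end would be about 29.8%.

The forecast, on the first view (“With excess partner, substrate and intermediate are both consumed, so the intermediate falls toward zero”), gave 5%, 8%, 6%, 1.5% and 0.1%, a row that rises, then falls.

The flask gives 3.45%, 10.2%, 20.8%, 25.3% and 16.0%, a row that rises, then falls, turning at a partner charge of 0.043 M.

    crystals ⇌ by-product, rate k1*(cs1 - [by-product]) while solid is left; crystals form when [by-product] > cs1 (solubility = 1.30 mM, k = 0.00185 s⁻¹)
    intermediate → product (k = 8.48 × 10⁻⁶ s⁻¹)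
    substrate + coupling partner → intermediate + by-product (k = 3.52 × 10⁻⁴ M⁻¹ s⁻¹)

The first view's level of one part in 11 fits north-east, which ends at 10.2%, while east ends lower and west higher. The turn lies close to my reckoned charge, and the top lies below my estimate. East's charge lies 10.1 times below the crossing level. There the half-life of substrate by the first step, the whole charge counted at once, is 9.1 d, ten times the 0.95 d of intermediate going to product.

The readings are calculated with made-up constants, noise included.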